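C1 = CO2H carbon, C3 = stereocentre, C14 = CH2 on the ring, C15 = chain-bearing ring carbon, C16 = ring CH, C17/C18 = ring C=O next to C16/C15.
Cuts, in retrosynthetic order: the C1 tert-butyl ester; the ring C15=C16 bond together with the ring O–C17 acyl bond (giving a 2-oxo acid plus Ph3P=C=C=O); C11–C12 and C7–C8 (B-alkyl Suzuki–Miyaura); C10=C11 and C6=C7 (Z-selective iodo-olefination of aldehydes); the alkene of citronellic acid (ozonolysis).
Forward: the chain grows from C1 towards C15 by two identical cycles (aldehyde → (Z)-2-iodoalkene → B-alkyl coupling), the second coupling bringing C12–C15/C18 as a dithiane-masked 2-oxo ester; the furan-2,5-dione, the only ring, is made last but one in a single operation.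
Enabling feature: in the 3-alkylfuran-2,5-dione, C15 is bonded directly to the C18 carbonyl, so opening the ring C=C leaves a 2-oxo acid, and the remaining C16H–C17(=O) pair is the two-carbon unit of ketenylidenetriphenylphosphorane; the five-membered ring forces the cis (maleic) geometry.
Stereochemistry: C3 (R) comes unchanged from (R)-(+)-citronellic acid; 6Z and 10Z come from kinetically Z-selective α-iodoethylidene Wittig reactions followed by stereoretentive Pd coupling.
Key step: step 11

Assumption: the two chain alkenes are read as Z (C5/C8 cis and C9/C12 cis) and C3 as R, as the SMILES encodes; the route is built for that isomer.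

Step 1
Reactants: 1 (R)-(+)-citronellic acid [(3R)-3,7-dimethyloct-6-enoic acid]
Product: 2 tert-butyl (3R)-3,7-dimethyloct-6-enoate
Conditions: Cl3CC(=NH)OtBu (2 equiv), CH2Cl2/cyclohexane, rt (no added Lewis acid)
Reagents that add atoms: tert-butyl 2,2,2-trichloroacetimidate, CC(C)(C)OC(=N)C(Cl)(Cl)Cl
Why: Trichloroacetimidate esterification, in which the carboxylic acid itself protonates the imidate and is O-alkylated, should give the tert-butyl ester without strong acid, so the trisubstituted alkene and the non-enolisable C3 centre stay untouched.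

Step 2
Reactants: 2 tert-butyl (3R)-3,7-dimethyloct-6-enoate
Product: 4 tert-butyl (3R)-3-methyl-6-oxohexanoate, via secondary ozonide 3 (not isolated)
Conditions: O3, CH2Cl2, −78 °C; then Me2S, −78 °C → rt
Reagents that add atoms: ozone, [O-][O+]=O
Why: Ozonolysis with reductive work-up cleaves the only C=C bond to the C6 aldehyde and acetone, leaving the ester and C3 unchanged.

Step 3
Reactants: 4 tert-butyl (3R)-3-methyl-6-oxohexanoate
Product: 5 tert-butyl (3R,6Z)-7-iodo-3-methyloct-6-enoate
Conditions: EtPPh3I, n-BuLi, THF, 0 °C → rt; I2, −78 °C; NaHMDS, −20 °C; then 4, −78 → −20 °C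
Reagents that add atoms: ethyltriphenylphosphonium iodide, CC[P+](c1ccccc1)(c1ccccc1)c1ccccc1.[I-]; iodine, II
Why: Stork–Zhao-type Wittig olefination with the non-stabilised α-iodoethylidene ylide should give the (Z)-2-iodo-2-alkene under kinetic control (iodine cis to the C5 chain), which fixes the later 6Z geometry; the hindered tert-butyl ester does not react with the ylide at low temperature.

Step 4
Reactants: 5 tert-butyl (3R,6Z)-7-iodo-3-methyloct-6-enoate; 6 acrolein diethyl acetal (3,3-diethoxyprop-1-ene)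
Product: 8 tert-butyl (3R,6Z)-10,10-diethoxy-3,7-dimethyldec-6-enoate, via alkyl-9-BBN 7 (not isolated)
Conditions: 6, 9-BBN, THF, rt; then 5, Pd(dppf)Cl2 (cat.), AsPh3 (cat.), Cs2CO3, DMF/THF/H2O, rt
Reagents that add atoms: none
Why: Anti-Markovnikov hydroboration of the terminal alkene followed by B-alkyl Suzuki–Miyaura coupling should replace iodine by the C8–C10 chain with retention of alkene geometry, so C8 ends up cis to C5 (6Z).

Step 5
Reactants: 8 tert-butyl (3R,6Z)-10,10-diethoxy-3,7-dimethyldec-6-enoate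
Product: 9 tert-butyl (3R,6Z)-3,7-dimethyl-10-oxodec-6-enoate
Conditions: 1 M aq. HCl, THF, rt
Reagents that add atoms: water, O
Why: Acid-catalysed acetal hydrolysis should release the C10 aldehyde under conditions too mild to cleave the tert-butyl ester or to isomerise the trisubstituted alkene.

Step 6
Reactants: 9 tert-butyl (3R,6Z)-3,7-dimethyl-10-oxodec-6-enoate
Product: 10 tert-butyl (3R,6Z,10Z)-11-iodo-3,7-dimethyldodeca-6,10-dienoate
Conditions: EtPPh3I, n-BuLi, THF, 0 °C → rt; I2, −78 °C; NaHMDS, −20 °C; then 9, −78 → −20 °C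
Reagents that add atoms: ethyltriphenylphosphonium iodide, CC[P+](c1ccccc1)(c1ccccc1)c1ccccc1.[I-]; iodine, II
Why: The same Stork–Zhao-type iodo-olefination should give the second (Z)-2-iodo-2-alkene (iodine cis to C9), which fixes the later 10Z geometry without touching the existing 6Z alkene.

Step 7
Reactants: 11 ethyl 1,3-dithiane-2-carboxylate; 12 allyl bromide
Product: 13 ethyl 2-(prop-2-en-1-yl)-1,3-dithiane-2-carboxylate
Conditions: NaH, DMF/toluene, 0 °C → rt
Reagents that add atoms: none
Why: Corey–Seebach-type alkylation of the doubly stabilised dithiane ester carbanion (a glyoxylate acyl-anion equivalent) with a reactive allylic bromide should proceed by clean SN2 C-alkylation.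

Step 8
Reactants: 10 tert-butyl (3R,6Z,10Z)-11-iodo-3,7-dimethyldodeca-6,10-dienoate; 13 ethyl 2-(prop-2-en-1-yl)-1,3-dithiane-2-carboxylate
Product: 15 ethyl 2-[(4Z,8Z,12R)-14-tert-butoxy-4,8,12-trimethyl-14-oxotetradeca-4,8-dien-1-yl]-1,3-dithiane-2-carboxylate, via alkyl-9-BBN 14 (not isolated)
Conditions: 13, 9-BBN, THF, rt; then 10, Pd(dppf)Cl2 (cat.), AsPh3 (cat.), Cs2CO3, DMF/THF/H2O, rt
Reagents that add atoms: none
Why: Terminal hydroboration and B-alkyl Suzuki–Miyaura coupling should join C11 to C12 with retention of the iodide geometry (10Z); both esters and the dithiane tolerate 9-BBN at rt and the mild aqueous base.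

Step 9
Reactants: 15 ethyl 2-[(4Z,8Z,12R)-14-tert-butoxy-4,8,12-trimethyl-14-oxotetradeca-4,8-dien-1-yl]-1,3-dithiane-2-carboxylate
Product: 16 16-tert-butyl 1-ethyl (6Z,10Z,14R)-6,10,14-trimethyl-2-oxohexadeca-6,10-dienedioate
Conditions: PhI(OCOCF3)2 (1.5 equiv), MeCN/H2O (9:1), 0 °C → rt
Reagents that add atoms: water, O
Why: Hypervalent-iodine oxidative dethioacetalisation should unmask the ketone, because sulfur is oxidised far faster than the trisubstituted alkenes and water captures the thionium ion, while both esters persist.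

Step 10
Reactants: 16 16-tert-butyl 1-ethyl (6Z,10Z,14R)-6,10,14-trimethyl-2-oxohexadeca-6,10-dienedioate
Product: 17 (6Z,10Z,14R)-16-tert-butoxy-6,10,14-trimethyl-2,16-dioxohexadeca-6,10-dienoic acid
Conditions: LiOH (1.1 equiv), THF/H2O, 0 °C; then 1 M HCl to pH 2
Reagents that add atoms: lithium hydroxide, [Li+].[OH-]
Why: Chemoselective saponification should cleave only the ethyl ester, which is activated by the adjacent ketone and reacts at 0 °C, whereas the hindered tert-butyl ester is not attacked.

Step 11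
Reactants: 17 (6Z,10Z,14R)-16-tert-butoxy-6,10,14-trimethyl-2,16-dioxohexadeca-6,10-dienoic acid; 18 (triphenylphosphoranylidene)ketene (Bestmann ylide)
Product: 20 tert-butyl (3R,6Z,10Z)-14-(2,5-dioxo-2,5-dihydrofuran-3-yl)-3,7,11-trimethyltetradeca-6,10-dienoate, via acyloxycarbonyl ylide 19 (not isolated)
Conditions: 18 (1.05 equiv, slow addition), THF (high dilution), 0 °C → rt, then 50 °C
Reagents that add atoms: none
Why: Proposed new method: the carboxylic O–H of 17 protonates the ylide carbon of Ph3P=C=C=O and the carboxylate adds to the resulting ketenylphosphonium ion to give the mixed-anhydride ylide 19, whose ylide carbon then attacks the neighbouring ketone C15 and expels Ph3P=O to form the C15=C16 bond. The closest known reaction type is the domino addition–intramolecular Wittig olefination of this same ylide with α-hydroxy ketones and α-hydroxy esters, which gives butenolides and tetronates; here the tethering atom is a carboxylate oxygen, so the ring obtained is a cyclic anhydride. The furan-2,5-dione ring closes in a 5-exo-trig sense (ylide carbon onto the exocyclic C=O of the ketone), the same mode as in the known butenolide closures. No stereocentre is formed, and the five-membered ring forces the cis arrangement of the two carbonyls, so no E/Z question arises. The step needs chemoselectivity for the 2-oxo acid, which the tert-butyl ester at C1 secures, and the cumulated ylide itself does not olefinate carbonyl groups, so olefination can only follow O–H addition. Ring closure must also outrun acyl transfer to the ylide carbon and intermolecular acylation, which the high electrophilicity of the 1,2-dicarbonyl ketone, the five-membered transition state, high dilution and slow addition of the ylide should secure.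

Step 12
Reactants: 20 tert-butyl (3R,6Z,10Z)-14-(2,5-dioxo-2,5-dihydrofuran-3-yl)-3,7,11-trimethyltetradeca-6,10-dienoate
Product: 22 (3R,6Z,10Z)-14-(2,5-dioxo-2,5-dihydrofuran-3-yl)-3,7,11-trimethyltetradeca-6,10-dienoic acid, via trimethylsilyl ester 21 (not isolated)
Conditions: TMSOTf, 2,6-lutidine, CH2Cl2, 0 °C; then cold pH 3 aqueous buffer
Reagents that add atoms: none
Why: Silyl-triflate-mediated tert-butyl ester cleavage (O-silylation, loss of the tert-butyl cation as isobutene under lutidine buffering, hydrolysis of the silyl ester on work-up) uses no nucleophile and no free protic acid, so the anhydride and both Z-alkenes should survive.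

Compound list
1 | (R)-(+)-citronellic acid, (3R)-3,7-dimethyloct-6-enoic acid | CC(C)=CCC[C@@H](C)CC(=O)O | starting material
2 | tert-butyl (3R)-3,7-dimethyloct-6-enoate | CC(C)=CCC[C@@H](C)CC(=O)OC(C)(C)C | intermediate
3 | secondary ozonide of 2, tert-butyl (3R)-5-(5,5-dimethyl-1,2,4-trioxolan-3-yl)-3-methylpentanoate (mixture at the ring CH) | CC1(C)OOC(CC[C@@H](C)CC(=O)OC(C)(C)C)O1 | intermediate (not isolated)
4 | tert-butyl (3R)-3-methyl-6-oxohexanoate | O=CCC[C@@H](C)CC(=O)OC(C)(C)C | intermediate
5 | tert-butyl (3R,6Z)-7-iodo-3-methyloct-6-enoate | C/C(I)=C/CC[C@@H](C)CC(=O)OC(C)(C)C | intermediate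
6 | acrolein diethyl acetal, 3,3-diethoxyprop-1-ene | C=CC(OCC)OCC | starting material
7 | 9-(3,3-diethoxypropyl)-9-borabicyclo[3.3.1]nonane | CCOC(CCB1C2CCCC1CCC2)OCC | intermediate (not isolated)
8 | tert-butyl (3R,6Z)-10,10-diethoxy-3,7-dimethyldec-6-enoate | C/C(=C/CC[C@@H](C)CC(=O)OC(C)(C)C)CCC(OCC)OCC | intermediate
9 | tert-butyl (3R,6Z)-3,7-dimethyl-10-oxodec-6-enoate | C/C(=C/CC[C@@H](C)CC(=O)OC(C)(C)C)CCC=O | intermediate
10 | tert-butyl (3R,6Z,10Z)-11-iodo-3,7-dimethyldodeca-6,10-dienoate | C/C(=C/CC[C@@H](C)CC(=O)OC(C)(C)C)CC/C=C(/C)I | intermediate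
11 | ethyl 1,3-dithiane-2-carboxylate | CCOC(=O)C1SCCCS1 | starting material
12 | allyl bromide, 3-bromoprop-1-ene | C=CCBr | starting material
13 | ethyl 2-(prop-2-en-1-yl)-1,3-dithiane-2-carboxylate | C=CCC1(C(=O)OCC)SCCCS1 | intermediate
14 | ethyl 2-[3-(9-borabicyclo[3.3.1]nonan-9-yl)propyl]-1,3-dithiane-2-carboxylate | CCOC(=O)C1(CCCB2C3CCCC2CCC3)SCCCS1 | intermediate (not isolated)
15 | ethyl 2-[(4Z,8Z,12R)-14-tert-butoxy-4,8,12-trimethyl-14-oxotetradeca-4,8-dien-1-yl]-1,3-dithiane-2-carboxylate | C/C(=C/CC[C@@H](C)CC(=O)OC(C)(C)C)CC/C=C(/C)CCCC1(C(=O)OCC)SCCCS1 | intermediate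
16 | 16-tert-butyl 1-ethyl (6Z,10Z,14R)-6,10,14-trimethyl-2-oxohexadeca-6,10-dienedioate | C/C(=C/CC[C@@H](C)CC(=O)OC(C)(C)C)CC/C=C(/C)CCCC(=O)C(=O)OCC | intermediate
17 | (6Z,10Z,14R)-16-tert-butoxy-6,10,14-trimethyl-2,16-dioxohexadeca-6,10-dienoic acid | C/C(=C/CC[C@@H](C)CC(=O)OC(C)(C)C)CC/C=C(/C)CCCC(=O)C(=O)O | intermediate
18 | (triphenylphosphoranylidene)ketene (Bestmann ylide) | O=C=C=P(c1ccccc1)(c1ccccc1)c1ccccc1 | starting material
19 | mixed-anhydride ylide, 2-(triphenylphosphoranylidene)acetic (6Z,10Z,14R)-16-tert-butoxy-6,10,14-trimethyl-2,16-dioxohexadeca-6,10-dienoic anhydride | C/C(=C/CC[C@@H](C)CC(=O)OC(C)(C)C)CC/C=C(/C)CCCC(=O)C(=O)OC(=O)C=P(c1ccccc1)(c1ccccc1)c1ccccc1 | intermediate (not isolated)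
20 | tert-butyl (3R,6Z,10Z)-14-(2,5-dioxo-2,5-dihydrofuran-3-yl)-3,7,11-trimethyltetradeca-6,10-dienoate | C/C(=C/CC[C@@H](C)CC(=O)OC(C)(C)C)CC/C=C(/C)CCCC1=CC(=O)OC1=O | intermediate
21 | trimethylsilyl (3R,6Z,10Z)-14-(2,5-dioxo-2,5-dihydrofuran-3-yl)-3,7,11-trimethyltetradeca-6,10-dienoate | C/C(=C/CC[C@@H](C)CC(=O)O[Si](C)(C)C)CC/C=C(/C)CCCC1=CC(=O)OC1=O | intermediate (not isolated)
22 | (3R,6Z,10Z)-14-(2,5-dioxo-2,5-dihydrofuran-3-yl)-3,7,11-trimethyltetradeca-6,10-dienoic acid | C/C(=C/CC[C@@H](C)CC(=O)O)CC/C=C(/C)CCCC1=CC(=O)OC1=O | target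

Total step count: 12. Longest linear sequence: 11 steps (steps 1–6 and 8–12); step 7 is a one-step side branch.

Steps most likely to fail

Step 11 (proposed new method). The mixed-anhydride ylide may transfer its acyl group to the ylide carbon or be acylated by a second molecule faster than it olefinates, and unreacted ylide may add to the electrophilic anhydride as it forms.

Step 9. Oxidation may spill over to the two electron-rich trisubstituted alkenes, hydrolysis of the ester-deactivated dithiane may stall, and upstream the sulfur may slow the palladium coupling of step 8. The fallback avoids sulfur and sets out from iodide 10. B-alkyl Suzuki–Miyaura coupling with borane 7 (made from 6 as in step 4) should give tert-butyl (3R,6Z,10Z)-14,14-diethoxy-3,7,11-trimethyltetradeca-6,10-dienoate F1. Hydrolysis with 1 M HCl/THF should give tert-butyl (3R,6Z,10Z)-3,7,11-trimethyl-14-oxotetradeca-6,10-dienoate F2. Horner–Wadsworth–Emmons reaction with methyl 2-[(tert-butyldimethylsilyl)oxy]-2-(dimethoxyphosphoryl)acetate (LiHMDS, THF, −78 °C → rt) should give 16-tert-butyl 1-methyl (6Z,10Z,14R)-2-[(tert-butyldimethylsilyl)oxy]-6,10,14-trimethylhexadeca-2,6,10-trienedioate F3, whose 2-ene geometry is irrelevant. Desilylation with Et3N·3HF in THF should give 16-tert-butyl 1-methyl (6Z,10Z,14R)-6,10,14-trimethyl-2-oxohexadeca-6,10-dienedioate F4. LiOH at 0 °C, as in step 10, returns to the route at 17.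

Step 3 (the same reasoning applies to step 6). The iodo ylide may decompose or be over-iodinated before it meets the aldehyde, the aldehyde may enolise, and Z-selectivity may erode. The fallback sets out from aldehyde 4. Still–Gennari olefination with methyl 2-[bis(2,2,2-trifluoroethoxy)phosphoryl]propanoate (KHMDS, 18-crown-6, THF, −78 °C) should give 8-tert-butyl 1-methyl (2Z,6R)-2,6-dimethyloct-2-enedioate F5. DIBAL-H in CH2Cl2 at −78 °C, which reduces the conjugated methyl ester in preference to the hindered tert-butyl ester, should give tert-butyl (3R,6Z)-8-hydroxy-3,7-dimethyloct-6-enoate F6. MsCl/Et3N followed by LiBr in THF should give tert-butyl (3R,6Z)-8-bromo-3,7-dimethyloct-6-enoate F7. Li2CuCl4-catalysed coupling with (1,3-dioxolan-2-ylmethyl)magnesium bromide (THF, −20 °C; α-attack with retention of alkene geometry) should give tert-butyl (3R,6Z)-9-(1,3-dioxolan-2-yl)-3,7-dimethylnon-6-enoate F8. Aqueous acid hydrolysis of the dioxolane returns to the route at aldehyde 9.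

Further compounds
F1 | step 9 | tert-butyl (3R,6Z,10Z)-14,14-diethoxy-3,7,11-trimethyltetradeca-6,10-dienoate | C/C(=C/CC[C@@H](C)CC(=O)OC(C)(C)C)CC/C=C(/C)CCC(OCC)OCC
F2 | step 9 | tert-butyl (3R,6Z,10Z)-3,7,11-trimethyl-14-oxotetradeca-6,10-dienoate | C/C(=C/CC[C@@H](C)CC(=O)OC(C)(C)C)CC/C=C(/C)CCC=O
F3 | step 9 | 16-tert-butyl 1-methyl (6Z,10Z,14R)-2-[(tert-butyldimethylsilyl)oxy]-6,10,14-trimethylhexadeca-2,6,10-trienedioate | C/C(=C/CC[C@@H](C)CC(=O)OC(C)(C)C)CC/C=C(/C)CCC=C(O[Si](C)(C)C(C)(C)C)C(=O)OC
F4 | step 9 | 16-tert-butyl 1-methyl (6Z,10Z,14R)-6,10,14-trimethyl-2-oxohexadeca-6,10-dienedioate | C/C(=C/CC[C@@H](C)CC(=O)OC(C)(C)C)CC/C=C(/C)CCCC(=O)C(=O)OC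
F5 | step 3 | 8-tert-butyl 1-methyl (2Z,6R)-2,6-dimethyloct-2-enedioate | C/C(=C/CC[C@@H](C)CC(=O)OC(C)(C)C)C(=O)OC
F6 | step 3 | tert-butyl (3R,6Z)-8-hydroxy-3,7-dimethyloct-6-enoate | C/C(=C/CC[C@@H](C)CC(=O)OC(C)(C)C)CO
F7 | step 3 | tert-butyl (3R,6Z)-8-bromo-3,7-dimethyloct-6-enoate | C/C(=C/CC[C@@H](C)CC(=O)OC(C)(C)C)CBr
F8 | step 3 | tert-butyl (3R,6Z)-9-(1,3-dioxolan-2-yl)-3,7-dimethylnon-6-enoate | C/C(=C/CC[C@@H](C)CC(=O)OC(C)(C)C)CCC1OCCO1
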